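The bicyclic peroxy-lactone is numbered C1 (lactone carbonyl), C2, C3 (peroxide-bearing CH), C4 and C6 (methyl-bearing ring carbons) and C7–C16 (side chain; methyl on C8, phenyl on C16). The plan exploits the O–C3–C2–C1(=O)–O–C4 array shared by ring A (1,2-dioxane) and ring B (γ-lactone): it is the imprint of hydroperoxide attack, CO insertion and hydroxyl capture on a C2=C3 vinyl group beside the C4 carbinol. One palladium-catalysed operation on an open-chain C6 hydroperoxide/C4 vinyl carbinol, with C4, C6 and C8 already set and C11 as a silyl ether, therefore forms O–C3, C2–C1 and C1–O, closes both rings and sets C3. The diene tail is attached afterwards by Julia–Kocienski olefination at C11.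

Key step: step 12

Assumption: (E)-5-phenylpent-4-en-1-ol, used in step 15, is taken to be a purchasable alcohol.

Step 1
Reactants: 1 (R)-citronellal
Product: 2 (4R)-4,8-dimethylnon-7-en-2-ol (C2 epimer mixture)
Conditions: MeMgBr, Et2O, 0 °C; then H2O
Reagents that add atoms: methylmagnesium bromide, C[Mg]Br
Why: Grignard addition to the aldehyde supplies the future C6 methyl carbon; the new carbinol centre forms unselectively and is erased in step 4, while C8 is taken unchanged from the chiral pool.

Step 2
Reactants: 2 (4R)-4,8-dimethylnon-7-en-2-ol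
Product: 4 (4R)-4-methylheptane-1,6-diol (C6 epimer mixture), via hydroxy aldehyde 3 (not isolated)
Conditions: O3, CH2Cl2/MeOH, −78 °C; then NaBH4, −78 °C → rt
Reagents that add atoms: ozone, [O-][O+]=O
Why: Ozonolysis cleaves the only alkene at the future C11 and the borohydride work-up reduces the aldehyde in the flask to the primary alcohol.

Step 3
Reactants: 4 (4R)-4-methylheptane-1,6-diol
Product: 5 (4R)-7-[(tert-butyldimethylsilyl)oxy]-4-methylheptan-2-ol (C2 epimer mixture)
Conditions: tBuMe2SiCl (1.05 equiv), imidazole, CH2Cl2, −20 → 0 °C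
Reagents that add atoms: tert-butyldimethylsilyl chloride, CC(C)(C)[Si](C)(C)Cl
Why: Selective silyl ether formation, since the bulky silyl chloride should react with the unhindered primary hydroxyl far faster than with the secondary one.

Step 4
Reactants: 5 (4R)-7-[(tert-butyldimethylsilyl)oxy]-4-methylheptan-2-ol
Product: 6 (4R)-7-[(tert-butyldimethylsilyl)oxy]-4-methylheptan-2-one
Conditions: TEMPO (cat.), KBr (cat.), NaOCl, NaHCO3, CH2Cl2/H2O, 0 °C
Reagents that add atoms: none
Why: Oxoammonium (Anelli) oxidation of the secondary alcohol gives the methyl ketone at buffered pH, which the silyl ether tolerates, and C8 is not enolisable.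

Step 5
Reactants: 6 (4R)-7-[(tert-butyldimethylsilyl)oxy]-4-methylheptan-2-one
Product: 8 tert-butyldimethyl{[(4R)-4-methyl-6-[(trimethylsilyl)oxy]hept-6-en-1-yl]oxy}silane, via lithium enolate 7 (not isolated)
Conditions: LiN(iPr)2, THF, −78 °C; then Me3SiCl, −78 → 0 °C; non-aqueous work-up
Reagents that add atoms: chlorotrimethylsilane, C[Si](C)(C)Cl
Why: Kinetic enolisation by the hindered amide should take a methyl proton and not one of the C7 methylene next to the branch, and O-silylation fixes the terminal enolsilane.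

Step 6
Reactants: 8 terminal enolsilane; 9 methyl pyruvate
Product: 10 methyl (2S,6R)-9-[(tert-butyldimethylsilyl)oxy]-2,6-dimethyl-4-oxo-2-[(trimethylsilyl)oxy]nonanoate
Conditions: Cu(OTf)2 (10 mol %), 2,2'-(propane-2,2-diyl)bis[(4S)-4-tert-butyl-4,5-dihydro-1,3-oxazole] (11 mol %), THF, −78 °C; filtration through silica without acid
Reagents that add atoms: none
Why: Catalytic enantioselective Mukaiyama aldol addition, in which pyruvate chelates the square-planar copper–bis(oxazoline) complex, a tert-butyl group blocks one face and the enolsilane should add to the si face, setting C4 as the (S)-configured tertiary silyl ether after silyl transfer.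

Step 7
Reactants: 10 aldol silyl ether
Product: 11 methyl (2S,6R)-9-[(tert-butyldimethylsilyl)oxy]-2,6-dimethyl-4-methylidene-2-[(trimethylsilyl)oxy]nonanoate
Conditions: Ph3PCH3Br, KOtBu, THF, 0 °C; then 10, −78 → 0 °C
Reagents that add atoms: methyltriphenylphosphonium bromide, C[P+](c1ccccc1)(c1ccccc1)c1ccccc1.[Br-]
Why: Wittig methylenation of the unhindered C6 ketone should outpace both enolisation and attack on the congested α-silyloxy ester, and the silyl group on the C4 oxygen shuts off retro-aldol cleavage.

Step 8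
Reactants: 11 methylidene ester
Product: 12 (2S,6R)-9-[(tert-butyldimethylsilyl)oxy]-2,6-dimethyl-4-methylidene-2-[(trimethylsilyl)oxy]nonanal
Conditions: iBu2AlH (1.1 equiv), CH2Cl2, −78 °C; MeOH, then aq potassium sodium tartrate
Reagents that add atoms: none
Why: Partial ester reduction should stop at the aluminium hemiacetal at −78 °C, helped by the fully substituted α-carbon, and release the aldehyde on work-up; C4 carries no hydrogen and cannot epimerise.

Step 9
Reactants: 12 α-silyloxy aldehyde
Product: 13 (3S,7R)-10-[(tert-butyldimethylsilyl)oxy]-3,7-dimethyl-5-methylidene-3-[(trimethylsilyl)oxy]dec-1-ene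
Conditions: Ph3PCH3Br, KOtBu, THF, 0 °C; then 12, 0 °C → rt
Reagents that add atoms: methyltriphenylphosphonium bromide, C[P+](c1ccccc1)(c1ccccc1)c1ccccc1.[Br-]
Why: Wittig methylenation of the non-enolisable aldehyde completes the C2=C3 vinyl group on C4.

Step 10
Reactants: 13 diene
Product: 14 (3S,7R)-10-[(tert-butyldimethylsilyl)oxy]-3,5,7-trimethyl-5-[(triethylsilyl)peroxy]-3-[(trimethylsilyl)oxy]dec-1-ene (C5 epimer mixture)
Conditions: Co(acac)2 (10 mol %), Et3SiH (2 equiv), O2 (1 atm), ClCH2CH2Cl, rt
Reagents that add atoms: dioxygen, O=O; triethylsilane, CC[SiH](CC)CC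
Why: Mukaiyama–Isayama hydroperoxysilylation, in which hydrogen-atom transfer from a cobalt hydride to the 1,1-disubstituted alkene gives the tertiary C6 radical that is trapped by O2 and silylated, whereas the vinyl group would give a secondary radical beside the fully substituted silyloxy carbon and should react much more slowly; C6 forms without control as both epimers.

Step 11
Reactants: 14 silyl peroxide (epimer mixture)
Product: 15 (3S,5R,7R)-10-[(tert-butyldimethylsilyl)oxy]-5-hydroperoxy-3,5,7-trimethyldec-1-en-3-ol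
Conditions: K2CO3, MeOH, 0 °C → rt; then separation of the C6 epimers on silica (preparative HPLC if needed)
Reagents that add atoms: none
Why: Methanolysis at silicon should release the tertiary hydroperoxide and the tertiary alcohol while the primary tert-butyldimethylsilyl ether is inert to carbonate in methanol, and the two epimers, which differ in the 1,3-relation of hydroxyl and hydroperoxyl groups, are then separated.

Step 12
Reactants: 15 hydroperoxy vinyl carbinol; 16 carbon monoxide
Product: 19 (3R,4aS,7aS)-3-[(2R)-5-[(tert-butyldimethylsilyl)oxy]-2-methylpentyl]-3,4a-dimethyltetrahydrofuro[3,2-c][1,2]dioxin-6(3H)-one, via alkylpalladium chloride 17 (not isolated), via acylpalladium chloride 18 (not isolated)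
Conditions: PdCl2(MeCN)2 (10 mol %), p-benzoquinone (1.5 equiv), NaOAc (2 equiv), CO (5 bar), 4 Å molecular sieves, THF/AcOH (4:1), 0 °C → rt
Reagents that add atoms: carbon monoxide (16), [C-]#[O+]
Why: Proposed new method: the C2=C3 alkene, π-bound to divalent palladium with help from the neighbouring C4 hydroxyl, should take up the outer oxygen of the C6 hydroperoxide at C3 on the face opposite the metal, the resulting C2 alkylpalladium 17 should insert CO, the acylpalladium 18 should be captured by the C4 hydroxyl, and p-benzoquinone should return the released zerovalent palladium to the divalent state. The closest known reaction type is the PdCl2-catalysed alkoxycarbonylative double cyclization of pent-4-ene-1,3-diols to cis-fused bicyclic lactones, and 6-exo peroxypalladation alone is known from palladium diacetate-catalysed cyclizations of unsaturated tertiary hydroperoxides to 1,2-dioxanes; new here is a hydroperoxide as the distal nucleophile of the carbonylative cascade. Ring A (1,2-dioxane) closes by 6-exo-trig O–C3 bond formation at the internal alkene carbon, and ring B (γ-lactone) closes by 5-exo-trig acyl capture at the C4 oxygen after the C2–C1 bond has formed. The new C3 centre is controlled by C4: a chair-like transition state with both ring methyl groups and the metal-bound alkene equatorial places CH2Pd cis to the C4 oxygen, peroxypalladation is reversible, and the cis adduct is the one that should lactonize fastest, to the cis-fused bicycle. The step needs Markovnikov (6-exo over 7-endo) attack, secured by the tether length, and survival of the O–O bond, for which no copper reoxidant is used (monovalent copper would cleave the hydroperoxide), chloride ligands keep the hydroperoxide off the metal, and CO pressure at low temperature should outrun β-hydride loss and ketonization of 17.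

Step 13
Reactants: 19 silyl-protected peroxy-lactone
Product: 20 (3R,4aS,7aS)-3-[(2R)-5-hydroxy-2-methylpentyl]-3,4a-dimethyltetrahydrofuro[3,2-c][1,2]dioxin-6(3H)-one
Conditions: HF·pyridine, pyridine, THF, 0 °C → rt
Reagents that add atoms: none
Why: Fluoride-mediated cleavage of the primary silyl ether under mildly acidic conditions, which the dialkyl peroxide and the lactone should tolerate.

Step 14
Reactants: 20 C11 alcohol
Product: 21 (4R)-5-[(3R,4aS,7aS)-3,4a-dimethyl-6-oxohexahydrofuro[3,2-c][1,2]dioxin-3-yl]-4-methylpentanal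
Conditions: Dess–Martin periodinane, NaHCO3, CH2Cl2, 0 °C → rt
Reagents that add atoms: none
Why: Buffered hypervalent-iodine oxidation of the primary alcohol should stop at the aldehyde and leave peroxide, lactone and all stereocentres untouched.

Step 15
Reactants: 22 (E)-5-phenylpent-4-en-1-ol; 23 1-phenyl-1H-tetrazole-5-thiol
Product: 24 1-phenyl-5-{[(4E)-5-phenylpent-4-en-1-yl]sulfanyl}-1H-tetrazole
Conditions: PPh3, iPrO2CN=NCO2iPr, THF, 0 °C → rt
Reagents that add atoms: none
Why: Mitsunobu thioetherification of the primary alcohol with the acidic tetrazole thiol; the (E)-styryl alkene takes no part.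

Step 16
Reactants: 24 sulfide
Product: 25 1-phenyl-5-{[(4E)-5-phenylpent-4-en-1-yl]sulfonyl}-1H-tetrazole
Conditions: (NH4)6Mo7O24·4H2O (10 mol %), 30% aq H2O2, EtOH, 0 °C → rt
Reagents that add atoms: hydrogen peroxide, OO
Why: Molybdate-catalysed oxidation takes the sulfide to the sulfone and should spare the styryl alkene.

Step 17
Reactants: 21 C11 aldehyde; 25 tetrazolyl sulfone
Product: 27 (3R,4aS,7aS)-3,4a-dimethyl-3-[(2R,5E,9E)-2-methyl-10-phenyldeca-5,9-dien-1-yl]tetrahydrofuro[3,2-c][1,2]dioxin-6(3H)-one, via potassium sulfonyl carbanion 26 (not isolated)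
Conditions: 25, KN(SiMe3)2, DME, −60 °C; then 21, −60 °C → rt
Reagents that add atoms: none
Why: Julia–Kocienski olefination, in which the preformed sulfonyl carbanion adds to the C11 aldehyde and Smiles rearrangement with loss of SO2 and tetrazolate gives the C11=C12 alkene, expected mainly E for a phenyltetrazolyl sulfone with potassium in DME; premetalation keeps free base away from the lactone and the C15=C16 geometry is carried in from 22.

Compound list
1 | (R)-citronellal | C[C@H](CCC=C(C)C)CC=O | starting material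
2 | (4R)-4,8-dimethylnon-7-en-2-ol (C2 epimer mixture) | C[C@H](CCC=C(C)C)CC(C)O | intermediate
3 | (4R)-6-hydroxy-4-methylheptanal (C6 epimer mixture, not isolated) | C[C@H](CCC=O)CC(C)O | intermediate
4 | (4R)-4-methylheptane-1,6-diol (C6 epimer mixture) | C[C@H](CCCO)CC(C)O | intermediate
5 | (4R)-7-[(tert-butyldimethylsilyl)oxy]-4-methylheptan-2-ol (C2 epimer mixture) | C[C@H](CCCO[Si](C)(C)C(C)(C)C)CC(C)O | intermediate
6 | (4R)-7-[(tert-butyldimethylsilyl)oxy]-4-methylheptan-2-one | C[C@H](CCCO[Si](C)(C)C(C)(C)C)CC(C)=O | intermediate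
7 | lithium enolate of 6, terminal (not isolated) | C[C@H](CCCO[Si](C)(C)C(C)(C)C)CC(=C)O[Li] | intermediate
8 | tert-butyldimethyl{[(4R)-4-methyl-6-[(trimethylsilyl)oxy]hept-6-en-1-yl]oxy}silane | C[C@H](CCCO[Si](C)(C)C(C)(C)C)CC(=C)O[Si](C)(C)C | intermediate
9 | methyl pyruvate | CC(=O)C(=O)OC | starting material
10 | methyl (2S,6R)-9-[(tert-butyldimethylsilyl)oxy]-2,6-dimethyl-4-oxo-2-[(trimethylsilyl)oxy]nonanoate | C[C@H](CCCO[Si](C)(C)C(C)(C)C)CC(=O)C[C@](C)(O[Si](C)(C)C)C(=O)OC | intermediate
11 | methyl (2S,6R)-9-[(tert-butyldimethylsilyl)oxy]-2,6-dimethyl-4-methylidene-2-[(trimethylsilyl)oxy]nonanoate | C[C@H](CCCO[Si](C)(C)C(C)(C)C)CC(=C)C[C@](C)(O[Si](C)(C)C)C(=O)OC | intermediate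
12 | (2S,6R)-9-[(tert-butyldimethylsilyl)oxy]-2,6-dimethyl-4-methylidene-2-[(trimethylsilyl)oxy]nonanal | C[C@H](CCCO[Si](C)(C)C(C)(C)C)CC(=C)C[C@](C)(O[Si](C)(C)C)C=O | intermediate
13 | (3S,7R)-10-[(tert-butyldimethylsilyl)oxy]-3,7-dimethyl-5-methylidene-3-[(trimethylsilyl)oxy]dec-1-ene | C[C@H](CCCO[Si](C)(C)C(C)(C)C)CC(=C)C[C@](C)(O[Si](C)(C)C)C=C | intermediate
14 | (3S,7R)-10-[(tert-butyldimethylsilyl)oxy]-3,5,7-trimethyl-5-[(triethylsilyl)peroxy]-3-[(trimethylsilyl)oxy]dec-1-ene (C5 epimer mixture) | C[C@H](CCCO[Si](C)(C)C(C)(C)C)CC(C)(OO[Si](CC)(CC)CC)C[C@](C)(O[Si](C)(C)C)C=C | intermediate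
15 | (3S,5R,7R)-10-[(tert-butyldimethylsilyl)oxy]-5-hydroperoxy-3,5,7-trimethyldec-1-en-3-ol (key-step precursor) | C[C@H](CCCO[Si](C)(C)C(C)(C)C)C[C@](OO)(C)C[C@](C=C)(C)O | intermediate
16 | carbon monoxide | [C-]#[O+] | starting material
17 | alkylpalladium chloride: ring A closed, C4 hydroxyl free, PdCl on C2 (not isolated) | C[C@H](CCCO[Si](C)(C)C(C)(C)C)C[C@]1(C)C[C@](C)(O)[C@H](C[Pd]Cl)OO1 | intermediate
18 | acylpalladium chloride: as 17 with C1(=O)PdCl on C2 (not isolated) | C[C@H](CCCO[Si](C)(C)C(C)(C)C)C[C@]1(C)C[C@](C)(O)[C@H](CC(=O)[Pd]Cl)OO1 | intermediate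
19 | (3R,4aS,7aS)-3-[(2R)-5-[(tert-butyldimethylsilyl)oxy]-2-methylpentyl]-3,4a-dimethyltetrahydrofuro[3,2-c][1,2]dioxin-6(3H)-one (key-step product) | C[C@H](CCCO[Si](C)(C)C(C)(C)C)C[C@]1(C)C[C@]2(C)OC(=O)C[C@@H]2OO1 | intermediate
20 | (3R,4aS,7aS)-3-[(2R)-5-hydroxy-2-methylpentyl]-3,4a-dimethyltetrahydrofuro[3,2-c][1,2]dioxin-6(3H)-one | C[C@H](CCCO)C[C@]1(C)C[C@]2(C)OC(=O)C[C@@H]2OO1 | intermediate
21 | (4R)-5-[(3R,4aS,7aS)-3,4a-dimethyl-6-oxohexahydrofuro[3,2-c][1,2]dioxin-3-yl]-4-methylpentanal | C[C@H](CCC=O)C[C@]1(C)C[C@]2(C)OC(=O)C[C@@H]2OO1 | intermediate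
22 | (E)-5-phenylpent-4-en-1-ol | OCCC/C=C/c1ccccc1 | starting material
23 | 1-phenyl-1H-tetrazole-5-thiol | Sc1nnnn1-c1ccccc1 | starting material
24 | 1-phenyl-5-{[(4E)-5-phenylpent-4-en-1-yl]sulfanyl}-1H-tetrazole | c1ccccc1/C=C/CCCSc1nnnn1-c1ccccc1 | intermediate
25 | 1-phenyl-5-{[(4E)-5-phenylpent-4-en-1-yl]sulfonyl}-1H-tetrazole | O=S(=O)(CCC/C=C/c1ccccc1)c1nnnn1-c1ccccc1 | intermediate
26 | potassium α-sulfonyl carbanion of 25 (not isolated) | [K+].[CH-](CC/C=C/c1ccccc1)S(=O)(=O)c1nnnn1-c1ccccc1 | intermediate
27 | (3R,4aS,7aS)-3,4a-dimethyl-3-[(2R,5E,9E)-2-methyl-10-phenyldeca-5,9-dien-1-yl]tetrahydrofuro[3,2-c][1,2]dioxin-6(3H)-one (CNP0365311.2) | C[C@H](CC/C=C/CC/C=C/c1ccccc1)C[C@]1(C)C[C@]2(C)OC(=O)C[C@@H]2OO1 | target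

Total step count: 17. Longest linear sequence: 15 steps (steps 1–14 and 17); the sulfone branch is steps 15–16.

Steps most likely to fail

1. Step 12. What may go wrong: the O–O bond is cleaved at palladium, alkylpalladium 17 collapses to the C3 ketone, or a palladium alkylperoxide oxidizes CO, each faster than carbonylation. The fallback uses known chemistry, the conjugate addition of a hydroperoxide to a butenolide, and sets out from aldehyde 12.
   - A Z-selective Still–Gennari olefination with methyl bis(2,2,2-trifluoroethyl)phosphonoacetate (KN(SiMe3)2, 18-crown-6, THF, −78 °C) should give Z-enoate F1.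
   - Citric acid in MeOH removes the trimethylsilyl group and the freed C4 hydroxyl closes onto the Z-ester to give butenolide F2.
   - The cobalt conditions of step 10 then meet only one electron-rich alkene and should give silyl peroxide F3 as both C6 epimers.
   - K2CO3 in MeOH at 0 °C frees hydroperoxide F4, and Et2NH in CF3CH2OH closes ring A by 6-exo conjugate addition of the hydroperoxide to C3, which can only give the cis-fused bicycle.
   - The C6-epimeric peroxy-lactone F5 is removed by chromatography at this rigid bicyclic stage, and the route is rejoined at 19.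

2. Step 10. What may go wrong: hydrogen-atom transfer to the vinyl group competes, so that both alkenes are peroxidised. The fallback sets out from ester 11, in which the C6 methylene is the only alkene, so the vinyl group is made only after the peroxide is in place.
   - The same cobalt conditions should give silyl peroxide ester F6.
   - iBu2AlH at −78 °C then gives peroxy aldehyde F7, and Wittig methylenation (Ph3PCH3Br, KOtBu, THF, −78 → 0 °C) gives 14, where the route is rejoined.
   - A tert-alkyl silyl peroxide has no α-hydrogen and a shielded O–O bond and should survive hydride and ylide at low temperature.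

3. Step 11. What may go wrong: the two open-chain C6 epimers co-elute. The fallback moves the separation behind the ring closure: the mixture of 15 and its (5S)-epimer F8 is submitted to step 12 as it is. The rigid cis-fused bicycles 19 and F5 differ in the relative orientation of three ring substituents and should separate on silica, and the route is rejoined at 19.

Further compounds
F1 | step 12 | methyl (2Z,4S,8R)-11-[(tert-butyldimethylsilyl)oxy]-4,8-dimethyl-6-methylidene-4-[(trimethylsilyl)oxy]undec-2-enoate | C[C@H](CCCO[Si](C)(C)C(C)(C)C)CC(=C)C[C@](C)(O[Si](C)(C)C)/C=C\C(=O)OC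
F2 | step 12 | (5S)-5-[(4R)-7-[(tert-butyldimethylsilyl)oxy]-4-methyl-2-methylideneheptyl]-5-methylfuran-2(5H)-one | C[C@H](CCCO[Si](C)(C)C(C)(C)C)CC(=C)C[C@]1(C)OC(=O)C=C1
F3 | step 12 | (5S)-5-[(4R)-7-[(tert-butyldimethylsilyl)oxy]-2,4-dimethyl-2-[(triethylsilyl)peroxy]heptyl]-5-methylfuran-2(5H)-one (C6 epimer mixture) | C[C@H](CCCO[Si](C)(C)C(C)(C)C)CC(C)(OO[Si](CC)(CC)CC)C[C@]1(C)OC(=O)C=C1
F4 | step 12 | (5S)-5-[(4R)-7-[(tert-butyldimethylsilyl)oxy]-2-hydroperoxy-2,4-dimethylheptyl]-5-methylfuran-2(5H)-one (C6 epimer mixture) | C[C@H](CCCO[Si](C)(C)C(C)(C)C)CC(C)(OO)C[C@]1(C)OC(=O)C=C1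
F5 | step 12 | (3S,4aS,7aS)-3-[(2R)-5-[(tert-butyldimethylsilyl)oxy]-2-methylpentyl]-3,4a-dimethyltetrahydrofuro[3,2-c][1,2]dioxin-6(3H)-one (C6 epimer of 19) | C[C@H](CCCO[Si](C)(C)C(C)(C)C)C[C@@]1(C)C[C@]2(C)OC(=O)C[C@@H]2OO1
F6 | step 10 | methyl (2S,6R)-9-[(tert-butyldimethylsilyl)oxy]-2,4,6-trimethyl-4-[(triethylsilyl)peroxy]-2-[(trimethylsilyl)oxy]nonanoate (C6 epimer mixture) | C[C@H](CCCO[Si](C)(C)C(C)(C)C)CC(C)(OO[Si](CC)(CC)CC)C[C@](C)(O[Si](C)(C)C)C(=O)OC
F7 | step 10 | (2S,6R)-9-[(tert-butyldimethylsilyl)oxy]-2,4,6-trimethyl-4-[(triethylsilyl)peroxy]-2-[(trimethylsilyl)oxy]nonanal (C6 epimer mixture) | C[C@H](CCCO[Si](C)(C)C(C)(C)C)CC(C)(OO[Si](CC)(CC)CC)C[C@](C)(O[Si](C)(C)C)C=O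
F8 | step 11 | (3S,5S,7R)-10-[(tert-butyldimethylsilyl)oxy]-5-hydroperoxy-3,5,7-trimethyldec-1-en-3-ol (C6 epimer of 15) | C[C@H](CCCO[Si](C)(C)C(C)(C)C)C[C@@](OO)(C)C[C@](C=C)(C)O
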